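**Retrosynthetic overview**

1. The target is 5,7-dihydroxy-2-nonacosyl-4H-chromen-4-one; both phenols are carried as methyl ethers and freed in the last step.
2. Feature the strategy rests on: on ring A the pyranone oxygen O1 (on C8a) and the carbonyl carbon C4 (on C4a) sit on adjacent ring carbons, and C4a has the oxygen-bearing C5 on its other side. This ortho oxygen/acyl pair next to an alkoxy group is what a 3-alkoxybenzyne gives when it takes up a carboxylic acid.
3. Key disconnection: O1–C8a, C4–C4a and O1–C2 together, back to 3,5-dimethoxy-2-(trimethylsilyl)phenyl triflate and dotriacont-2-ynoic acid. The pyranone (ring C) is the only ring built; ring A is bought.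
4. The silyl triflate comes from 3,5-dimethoxyphenol by carbamate-directed ortho-silylation and one-pot decarbamoylation/triflation. The ynoic acid comes from 1-triacontanol by oxidation, one-carbon alkyne homologation and carboxylation.

Key step: step 7

Remark: the target is achiral and its side chain is unbranched C29, so C2, C3, C4 and the chain are taken from one C32 2-ynoic acid; ring atoms are given in chromone numbering.

**Step 1**
Reactants: 1 3,5-dimethoxyphenol
Product: 2 3,5-dimethoxyphenyl N-isopropylcarbamate
Conditions: i-PrNCO (1.5 equiv), Et3N (0.2 equiv), CH2Cl2, rt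
Reagents that add atoms: isopropyl isocyanate, CC(C)N=C=O
Why: Amine-catalysed addition of the phenol O–H across the isocyanate (carbamoylation) should install a strong, later mildly removable directing group.

**Step 2**
Reactants: 2 3,5-dimethoxyphenyl N-isopropylcarbamate
Product: 6 3,5-dimethoxy-2-(trimethylsilyl)phenyl N-isopropylcarbamate, via N-silyl carbamate 3 (not isolated), via aryllithium 4 (not isolated), via N-silyl arylsilane 5 (not isolated)
Conditions: TBSOTf (1.1 equiv), TMEDA, Et2O, 0 °C → rt; then TMEDA, n-BuLi (2 equiv), −78 °C; then Me3SiCl, −78 °C → rt; aq. NaHSO4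
Reagents that add atoms: chlorotrimethylsilane, C[Si](C)(C)Cl
Why: In situ N-silylation masks the N–H, and directed ortho-metalation should then occur at the carbon between the carbamate and a methoxy group (the two such sites are equivalent by symmetry), which is activated by both groups and preferred over the site between the two weaker methoxy directors; silyl chloride quench and acidic work-up (loss of the N-silyl group) give 6.

**Step 3**
Reactants: 6 3,5-dimethoxy-2-(trimethylsilyl)phenyl N-isopropylcarbamate
Product: 8 3,5-dimethoxy-2-(trimethylsilyl)phenyl trifluoromethanesulfonate, via silylphenol 7 (not isolated)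
Conditions: DBU (1.5 equiv), Et2NH (1.25 equiv), MeCN, 40 °C; then PhNTf2 (1.5 equiv), rt
Reagents that add atoms: N-phenylbis(trifluoromethanesulfonimide), O=S(=O)(N(c1ccccc1)S(=O)(=O)C(F)(F)F)C(F)(F)F
Why: DBU deprotonates the carbamate N–H and the phenoxide is expelled (E1cB), diethylamine traps the isopropyl isocyanate as a urea, and the phenoxide is triflated in the same pot by the mild triflyl donor without touching the aryl–silicon bond.

**Step 4**
Reactants: 9 1-triacontanol
Product: 10 triacontanal
Conditions: TEMPO (cat.), PhI(OAc)2 (1.1 equiv), CH2Cl2, 35 °C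
Reagents that add atoms: none
Why: Oxoammonium-mediated oxidation of a primary alcohol under anhydrous conditions should stop at the aldehyde, and the warm chlorinated solvent keeps the waxy substrate dissolved.

**Step 5**
Reactants: 10 triacontanal; 11 dimethyl (1-diazo-2-oxopropyl)phosphonate
Product: 12 hentriacont-1-yne
Conditions: K2CO3 (2 equiv), MeOH/THF, rt → 40 °C
Reagents that add atoms: dimethyl (1-diazo-2-oxopropyl)phosphonate (compound 11), COP(=O)(OC)C(=[N+]=[N-])C(C)=O
Why: Ohira–Bestmann homologation: methanolysis of 11 releases the diazomethylphosphonate anion, which olefinates the aldehyde; loss of N2 and 1,2-hydride shift of the alkylidene carbene give the terminal alkyne with one added carbon.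

**Step 6**
Reactants: 12 hentriacont-1-yne
Product: 15 dotriacont-2-ynoic acid, via lithium acetylide 13 (not isolated), via lithium ynoate 14 (not isolated)
Conditions: n-BuLi (1.1 equiv), THF, 0 °C; then CO2 (g), 0 °C → rt; aq. HCl
Reagents that add atoms: carbon dioxide, O=C=O
Why: Deprotonation of the terminal alkyne and carboxylation of the acetylide is a standard route to 2-alkynoic acids, and the only acidic C–H in 12 is the alkyne hydrogen.

**Step 7**
Reactants: 8 3,5-dimethoxy-2-(trimethylsilyl)phenyl trifluoromethanesulfonate (1.5 equiv); 15 dotriacont-2-ynoic acid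
Product: 19 5,7-dimethoxy-2-nonacosyl-4H-chromen-4-one, via cesium ynoate 16 (not isolated), via 3,5-dimethoxybenzyne 17 (not isolated), via acylphenoxide 18 (not isolated)
Conditions: CsF (4 equiv), THF, 125 °C, sealed tube
Reagents that add atoms: none
Why: CsF turns acid 15 into cesium ynoate 16 and removes the silyl group from 8, so that loss of triflate unmasks aryne 17 with its triple bond across the future C4a and C8a; the carboxylate oxygen bonds to C8a, the C4a carbanion closes onto the adjacent ester carbonyl (4-exo-trig), and opening of that four-membered alkoxide with rupture of the old acyl C–O bond leaves acylphenoxide 18, a net insertion of the aryne into the carboxylic C–O bond (O1–C8a and C4–C4a made). The phenoxide then adds to the chain-bearing ynone carbon in a 6-endo-dig oxa-Michael closure (O1–C2), and the allenolate takes up at C3 the proton held as bifluoride, giving the pyranone ring directly in its final oxidation state with no new stereocentre. The closest known reaction type is the fluoride-induced aryne insertion into the C–O bond of carboxylic acids, which with α,β-unsaturated and arylpropiolic acids runs on by oxa-Michael addition to 4-chromanones and flavones; the aliphatic long-chain ynoic acid and the dimethoxyaryne are new substrates within that class. Three selectivities are needed: oxygen must bond to C8a and not C4a, which the methoxy group at the future C5 secures because its inductive pull and the distortion it imposes on the aryne make the remote carbon the electrophilic one and place the carbanion beside it; acyl transfer must outrun protonation of the aryl anion (which would end at the simple aryl ester), which the excess CsF and the high temperature favour; and 6-endo closure must beat 5-exo closure to the aurone, which the conjugate polarisation of the ynone and the aprotic medium favour.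

**Step 8**
Reactants: 19 5,7-dimethoxy-2-nonacosyl-4H-chromen-4-one
Product: 21 5,7-dihydroxy-2-nonacosyl-4H-chromen-4-one, via bis(dibromoboryl) ether 20 (not isolated)
Conditions: BBr3 (6 equiv), CH2Cl2, 0 °C → 40 °C; then ice/H2O
Reagents that add atoms: none
Why: Lewis-acid cleavage of aryl methyl ethers with BBr3: the C5 ether, chelated to the C4 carbonyl, should go first and the C7 ether on warming, while the pyranone and the saturated chain are inert; hydrolysis of the aryl borates gives the diol.

**Compound list**

1 | 3,5-dimethoxyphenol | COc1cc(O)cc(OC)c1 | starting material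
2 | 3,5-dimethoxyphenyl N-isopropylcarbamate | COc1cc(OC(=O)NC(C)C)cc(OC)c1 | intermediate
3 | 3,5-dimethoxyphenyl N-(tert-butyldimethylsilyl)-N-isopropylcarbamate | COc1cc(OC(=O)N(C(C)C)[Si](C)(C)C(C)(C)C)cc(OC)c1 | intermediate
4 | 2-lithio-3,5-dimethoxyphenyl N-(tert-butyldimethylsilyl)-N-isopropylcarbamate | [Li]c1c(OC)cc(OC)cc1OC(=O)N(C(C)C)[Si](C)(C)C(C)(C)C | intermediate
5 | 3,5-dimethoxy-2-(trimethylsilyl)phenyl N-(tert-butyldimethylsilyl)-N-isopropylcarbamate | COc1cc(OC)c([Si](C)(C)C)c(OC(=O)N(C(C)C)[Si](C)(C)C(C)(C)C)c1 | intermediate
6 | 3,5-dimethoxy-2-(trimethylsilyl)phenyl N-isopropylcarbamate | COc1cc(OC)c([Si](C)(C)C)c(OC(=O)NC(C)C)c1 | intermediate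
7 | 3,5-dimethoxy-2-(trimethylsilyl)phenol (present as its amidinium phenoxide) | COc1cc(O)c([Si](C)(C)C)c(OC)c1 | intermediate
8 | 3,5-dimethoxy-2-(trimethylsilyl)phenyl trifluoromethanesulfonate | COc1cc(OC)c([Si](C)(C)C)c(OS(=O)(=O)C(F)(F)F)c1 | intermediate
9 | 1-triacontanol | CCCCCCCCCCCCCCCCCCCCCCCCCCCCCCO | starting material
10 | triacontanal | CCCCCCCCCCCCCCCCCCCCCCCCCCCCCC=O | intermediate
11 | dimethyl (1-diazo-2-oxopropyl)phosphonate | COP(=O)(OC)C(=[N+]=[N-])C(C)=O | starting material
12 | hentriacont-1-yne | CCCCCCCCCCCCCCCCCCCCCCCCCCCCCC#C | intermediate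
13 | hentriacont-1-yn-1-yllithium | CCCCCCCCCCCCCCCCCCCCCCCCCCCCCC#C[Li] | intermediate
14 | lithium dotriacont-2-ynoate | CCCCCCCCCCCCCCCCCCCCCCCCCCCCCC#CC(=O)[O-].[Li+] | intermediate
15 | dotriacont-2-ynoic acid | CCCCCCCCCCCCCCCCCCCCCCCCCCCCCC#CC(=O)O | intermediate
16 | cesium dotriacont-2-ynoate | CCCCCCCCCCCCCCCCCCCCCCCCCCCCCC#CC(=O)[O-].[Cs+] | intermediate
17 | 3,5-dimethoxybenzyne (3,5-dimethoxy-1,2-didehydrobenzene) | COC1=CC(OC)=CC#C1 | intermediate
18 | cesium 2-(dotriacont-2-ynoyl)-3,5-dimethoxyphenolate | CCCCCCCCCCCCCCCCCCCCCCCCCCCCCC#CC(=O)c1c(OC)cc(OC)cc1[O-].[Cs+] | intermediate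
19 | 5,7-dimethoxy-2-nonacosyl-4H-chromen-4-one | CCCCCCCCCCCCCCCCCCCCCCCCCCCCCc1cc(=O)c2c(OC)cc(OC)cc2o1 | intermediate
20 | 5,7-bis[(dibromoboryl)oxy]-2-nonacosyl-4H-chromen-4-one | CCCCCCCCCCCCCCCCCCCCCCCCCCCCCc1cc(=O)c2c(OB(Br)Br)cc(OB(Br)Br)cc2o1 | intermediate
21 | 5,7-dihydroxy-2-nonacosyl-4H-chromen-4-one | CCCCCCCCCCCCCCCCCCCCCCCCCCCCCc1cc(=O)c2c(O)cc(O)cc2o1 | target

**Totals**

Total step count: 8. Longest linear sequence: 5 steps (steps 1, 2, 3, 7, 8, or steps 4, 5, 6, 7, 8).

**Steps most likely to fail**

Step 7. Several things may divert the sequence: the aryl anion may be protonated before it reaches the ester carbonyl, which ends at the simple aryl ynoate; it may attack the alkyne terminus of the ester, a coumarin-type closure; the phenoxide may close 5-exo; or the ynoate may lose CO2 at 125 °C. The fallback uses known palladium chemistry and sets out from carbamate 2 and alkyne 12. Carbamate 2 is N-silylated and lithiated as in step 2 (through 3 and 4), but aryllithium 4 is quenched with iodine to give 2-iodo-3,5-dimethoxyphenyl N-(tert-butyldimethylsilyl)-N-isopropylcarbamate F1. Work-up with aq. NaHSO4 gives 2-iodo-3,5-dimethoxyphenyl N-isopropylcarbamate F2, and DBU/Et2NH in MeCN at 40 °C frees 2-iodo-3,5-dimethoxyphenol F3. F3 and alkyne 12 are then joined by carbonylative Sonogashira coupling with PdCl2(dppf) (dppf = 1,1'-bis(diphenylphosphino)ferrocene) under CO in Et2NH at 120 °C. The resulting 1-(2-hydroxy-4,6-dimethoxyphenyl)dotriacont-2-yn-1-one F4 cyclises under the secondary amine, through its β-enaminone, to the chromone, and the route is rejoined at 19.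

Step 2. Lithiation may occur at the carbon between the two methoxy groups, or the carbamoyl group may migrate to carbon (anionic ortho-Fries shift) before the silyl chloride is added. The fallback replaces directed metalation by halogen–metal exchange and sets out from phenol 1. Bromination with NBS in CH2Cl2 at −78 °C gives 2-bromo-3,5-dimethoxyphenol F5, which is separated by chromatography from the isomer brominated between the methoxy groups. Hexamethyldisilazane in THF at reflux gives (2-bromo-3,5-dimethoxyphenoxy)trimethylsilane F6. n-BuLi in THF at −78 °C effects bromine–lithium exchange to (2-lithio-3,5-dimethoxyphenoxy)trimethylsilane F7, which undergoes 1,3-shift of silicon from oxygen to carbon (retro-Brook) to lithium 3,5-dimethoxy-2-(trimethylsilyl)phenolate F8. Tf2O added to the same flask triflates F8, and the route is rejoined at 8.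

Step 5. The waxy aldehyde dissolves poorly in the methanolic medium, so homologation may be slow enough for base-mediated aldol self-condensation to compete, leaving conversion incomplete. The fallback is a Corey–Fuchs sequence from aldehyde 10. CBr4 and PPh3 in CH2Cl2 give 1,1-dibromohentriacont-1-ene F9. n-BuLi (2.2 equiv) in THF, −78 → 0 °C, converts F9 by bromine–lithium exchange, α-elimination and 1,2-hydride shift, then deprotonation, directly into lithium acetylide 13. This is carboxylated as in step 6, so the route is rejoined at 13 without isolating 12.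

**Further compounds**

F1 | step 7 | 2-iodo-3,5-dimethoxyphenyl N-(tert-butyldimethylsilyl)-N-isopropylcarbamate | COc1cc(OC)c(I)c(OC(=O)N(C(C)C)[Si](C)(C)C(C)(C)C)c1
F2 | step 7 | 2-iodo-3,5-dimethoxyphenyl N-isopropylcarbamate | COc1cc(OC)c(I)c(OC(=O)NC(C)C)c1
F3 | step 7 | 2-iodo-3,5-dimethoxyphenol | COc1cc(O)c(I)c(OC)c1
F4 | step 7 | 1-(2-hydroxy-4,6-dimethoxyphenyl)dotriacont-2-yn-1-one | CCCCCCCCCCCCCCCCCCCCCCCCCCCCCC#CC(=O)c1c(OC)cc(OC)cc1O
F5 | step 2 | 2-bromo-3,5-dimethoxyphenol | COc1cc(O)c(Br)c(OC)c1
F6 | step 2 | (2-bromo-3,5-dimethoxyphenoxy)trimethylsilane | COc1cc(O[Si](C)(C)C)c(Br)c(OC)c1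
F7 | step 2 | (2-lithio-3,5-dimethoxyphenoxy)trimethylsilane | COc1cc(O[Si](C)(C)C)c([Li])c(OC)c1
F8 | step 2 | lithium 3,5-dimethoxy-2-(trimethylsilyl)phenolate | COc1cc([O-])c([Si](C)(C)C)c(OC)c1.[Li+]
F9 | step 5 | 1,1-dibromohentriacont-1-ene | CCCCCCCCCCCCCCCCCCCCCCCCCCCCCC=C(Br)Br
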